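**Retrosynthetic overview**
- The side chain is joined at C1'–C2' rather than at the ring–C1' bond: a chloromethyl hydroxyquinone is coupled with an (E)-alkenylalane made in situ from a C28 terminal enyne, and the carboalumination sets the 2'E alkene.
- The benzoquinone, the only ring in the target, is built de novo by a Moore diradical cyclisation of a 4-hydroxy-4-propynylcyclobutenone (key step). This comes from squaric acid and propyne, and a tBuO/MeO squarate encodes the OH/OMe regiochemistry.
- The C28 enyne comes from acetylide plus a C26 homoallylic iodide, itself built from 5-bromo-2-methylpent-2-ene and four units of (E)-2,5-diiodopent-2-ene by iterative Negishi coupling.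
- Ring order: cyclobutenedione (starting-material ring) → cyclobutenone → 1,4-benzoquinone (step 4); no other ring is formed.

Assumption: the target has no stereocentres, so "single enantiomer" is read as the single all-E (2E,6E,10E,14E,18E) geometric isomer.

**Step 1**
Reactants: 1 squaric acid
Product: 2 dimethyl squarate (3,4-dimethoxycyclobut-3-ene-1,2-dione)
Conditions: HC(OMe)3, MeOH, reflux, 24 h
Reagents that add atoms: trimethyl orthoformate, COC(OC)OC (methanol, CO)
Why: Orthoester-driven esterification of the vinylogous diacid (standard squarate ester synthesis).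

**Step 2**
Reactants: 2 dimethyl squarate
Product: 3 3-tert-butoxy-4-methoxycyclobut-3-ene-1,2-dione
Conditions: t-BuOK (1.0 equiv), THF, −78 → −40 °C; AcOH quench
Reagents that add atoms: potassium tert-butoxide, CC(C)(C)[O-].[K+] (tBu is the OH protecting group)
Why: Vinylogous transesterification by addition–elimination; it stops at mono-exchange because the released methoxide is the weaker base and the first tBuO group shields the ring against a second exchange.

**Step 3**
Reactants: 3 mixed squarate; 4 propyne
Product: 5 2-tert-butoxy-4-hydroxy-3-methoxy-4-(prop-1-yn-1-yl)cyclobut-2-en-1-one (racemic; the stereocentre is destroyed in step 4)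
Conditions: 4, n-BuLi, THF, −78 °C; then 3, −78 °C, 30 min; aq. NH4Cl
Reagents that add atoms: none
Why: 1,2-addition of the lithium acetylide to a squarate carbonyl (Moore/Liebeskind protocol); the bulky tBuO group blocks its neighbouring carbonyl, so attack occurs at the carbonyl next to C–OMe.

**Step 4 (key step)**
Reactants: 5 propynyl cyclobutenone
Product: 6 2-tert-butoxy-3-methoxy-6-methyl-1,4-benzoquinone (fumigatin tert-butyl ether; C5–H free)
Conditions: p-xylene (0.02 M), 138 °C, 30–60 min, Ar
Reagents that add atoms: none
Why: Moore rearrangement: 4π ring opening gives the enynylketene, the ketene carbon bonds to the methyl-bearing alkyne carbon to close the ring as a σ-aryl/phenoxyl diradical (the C–C bond forms in this diradical cyclisation), and H-atom transfer from OH to the aryl radical gives the quinone; connectivity places tBuO beside the methyl-flanked carbonyl and MeO beside the C–H-flanked carbonyl.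

**Step 5**
Reactants: 6 tert-butoxy quinone
Product: 7 2-(chloromethyl)-5-hydroxy-6-methoxy-3-methyl-1,4-benzoquinone
Conditions: (CH2O)n, HCl(g), AcOH, 23–40 °C
Reagents that add atoms: paraformaldehyde, C=O; hydrogen chloride, Cl
Why: Chloromethylation at the only ring C–H (as for menadione and CoQ0), with HCl also cleaving the vinylogous tert-butyl ester to unmask the hydroxyl.

**Step 6**
Reactants: 8 pent-3-yn-1-ol
Product: 9 (E)-4-iodopent-3-en-1-ol
Conditions: Cp2Zr(H)Cl (2.5 equiv), THF, 23 → 50 °C; then I2, 0 °C
Reagents that add atoms: iodine, II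
Why: Schwartz syn-hydrozirconation with equilibration of Zr to the less hindered methyl-bearing carbon, then iodinolysis with retention, sets the E trisubstituted vinyl iodide.

**Step 7**
Reactants: 9 iodo alcohol
Product: 10 (E)-2,5-diiodopent-2-ene
Conditions: I2, PPh3, imidazole, CH2Cl2, 0 °C
Reagents that add atoms: iodine, II
Why: Appel iodination of the primary alcohol; the vinyl iodide and its geometry are untouched.

**Step 8**
Reactants: 11 5-bromo-2-methylpent-2-ene; 10 diiodide
Product: 12 (E)-1-iodo-4,8-dimethylnona-3,7-diene
Conditions: 11, Mg, THF; ZnCl2; then 10 (1.0 equiv), PdCl2(DPEphos) 2 mol %, THF, 23 °C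
Reagents that add atoms: none
Why: Negishi alkyl–alkenyl coupling; Pd inserts only into the C(sp2)–I bond and couples with retention, leaving the primary iodide for the next cycle.

**Step 9**
Reactants: 12 C11 iodide; 10 diiodide
Product: 13 (3E,7E)-1-iodo-4,8,12-trimethyltrideca-3,7,11-triene
Conditions: t-BuLi (2.1 equiv), Et2O, −78 °C; ZnBr2, THF; 10, PdCl2(DPEphos) 2 mol %, 23 °C
Reagents that add atoms: none
Why: I/Li exchange, transmetalation to zinc and chemoselective Negishi coupling add one E-isoprene unit with retention.

**Step 10**
Reactants: 13 C16 iodide; 10 diiodide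
Product: 14 (3E,7E,11E)-1-iodo-4,8,12,16-tetramethylheptadeca-3,7,11,15-tetraene
Conditions: as step 9
Reagents that add atoms: none
Why: Same iterative Negishi homologation; the new alkene geometry is carried in from 10.

**Step 11**
Reactants: 14 C21 iodide; 10 diiodide
Product: 15 (3E,7E,11E,15E)-1-iodo-4,8,12,16,20-pentamethylhenicosa-3,7,11,15,19-pentaene
Conditions: as step 9
Reagents that add atoms: none
Why: Same iterative Negishi homologation, stereoretentive at the vinyl iodide.

**Step 12**
Reactants: 15 C26 iodide; 16 lithium acetylide–ethylenediamine complex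
Product: 17 (5E,9E,13E,17E)-6,10,14,18,22-pentamethyltricosa-5,9,13,17,21-pentaen-1-yne
Conditions: 16 (3 equiv), DMSO–THF, 5 → 23 °C
Reagents that add atoms: none
Why: SN2 alkynylation of the primary iodide; no alkene is touched.

**Step 13**
Reactants: 17 C28 enyne; 7 chloromethyl hydroxyquinone
Product: 18 3-demethylubiquinone-6, i.e. 2-hydroxy-3-methoxy-6-methyl-5-[(2E,6E,10E,14E,18E)-3,7,11,15,19,23-hexamethyltetracosa-2,6,10,14,18,22-hexaenyl]-1,4-benzoquinone
Conditions: 17, Me3Al (2 equiv), Cp2ZrCl2 (0.25 equiv), ClCH2CH2Cl, 0 → 23 °C; remove volatiles; THF, Ni(0) [NiCl2(PPh3)2 / 2 n-BuLi, 5 mol %]; add 7 (1.2 equiv, pre-treated with 1.0 equiv Me3Al, THF, −78 °C), −20 → 23 °C; dilute HCl work-up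
Reagents that add atoms: trimethylaluminium, C[Al](C)C
Why: Zr-catalysed Negishi carboalumination adds Me and Al syn across the alkyne (Me to the internal carbon), fixing the 2'E geometry, and the alkenylalane then undergoes Lipshutz-type Ni(0) sp3–sp2 coupling with the quinonylmethyl chloride with retention; the acidic OH is masked in situ as its dimethylaluminium salt.

**Compound list**
1 | squaric acid | OC1=C(O)C(=O)C1=O | starting material
2 | dimethyl squarate | COC1=C(OC)C(=O)C1=O | intermediate
3 | 3-tert-butoxy-4-methoxycyclobut-3-ene-1,2-dione | COC1=C(OC(C)(C)C)C(=O)C1=O | intermediate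
4 | propyne | CC#C | starting material
5 | 2-tert-butoxy-4-hydroxy-3-methoxy-4-(prop-1-ynyl)cyclobut-2-en-1-one (racemic) | CC#CC1(O)C(OC)=C(OC(C)(C)C)C1=O | intermediate
6 | 2-tert-butoxy-3-methoxy-6-methyl-1,4-benzoquinone | CC1=CC(=O)C(OC)=C(OC(C)(C)C)C1=O | intermediate
7 | 2-(chloromethyl)-5-hydroxy-6-methoxy-3-methyl-1,4-benzoquinone | CC1=C(CCl)C(=O)C(OC)=C(O)C1=O | intermediate
8 | pent-3-yn-1-ol | CC#CCCO | starting material
9 | (E)-4-iodopent-3-en-1-ol | C/C(I)=C\CCO | intermediate
10 | (E)-2,5-diiodopent-2-ene | C/C(I)=C\CCI | intermediate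
11 | 5-bromo-2-methylpent-2-ene | CC(C)=CCCBr | starting material
12 | (E)-1-iodo-4,8-dimethylnona-3,7-diene | CC(C)=CCC/C(C)=C/CCI | intermediate
13 | (3E,7E)-1-iodo-4,8,12-trimethyltrideca-3,7,11-triene | CC(C)=CCC/C(C)=C/CC/C(C)=C/CCI | intermediate
14 | (3E,7E,11E)-1-iodo-4,8,12,16-tetramethylheptadeca-3,7,11,15-tetraene | CC(C)=CCC/C(C)=C/CC/C(C)=C/CC/C(C)=C/CCI | intermediate
15 | (3E,7E,11E,15E)-1-iodo-4,8,12,16,20-pentamethylhenicosa-3,7,11,15,19-pentaene | CC(C)=CCC/C(C)=C/CC/C(C)=C/CC/C(C)=C/CC/C(C)=C/CCI | intermediate
16 | lithium acetylide–ethylenediamine complex | [Li]C#C.NCCN | starting material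
17 | (5E,9E,13E,17E)-6,10,14,18,22-pentamethyltricosa-5,9,13,17,21-pentaen-1-yne | CC(C)=CCC/C(C)=C/CC/C(C)=C/CC/C(C)=C/CC/C(C)=C/CCC#C | intermediate
18 | 3-demethylubiquinone-6 | COC1=C(O)C(=O)C(C)=C(C/C=C(\C)CC/C=C(\C)CC/C=C(\C)CC/C=C(\C)CC/C=C(\C)CCC=C(C)C)C1=O | target

**Totals**
Total steps: 13. Longest linear sequence: 8 (steps 6 → 7 → 8 → 9 → 10 → 11 → 12 → 13).

**Three steps most likely to fail**
1. Step 3 (with step 2): clean mono-exchange and regioselective acetylide addition to the unsymmetrical squarate; the wrong regioisomer would give the isomeric quinone (OH and OMe interchanged). Fallback: replace steric control by combined steric and electronic control. Use 3-methoxy-4-(triisopropylsilyloxy)cyclobutenedione, made from 2 by mono-saponification and silylation. The silyloxy group is both bulkier and a poorer donor, so both effects direct attack next to C–OMe, and the silyl group is lost in step 5.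
2. Step 5: chloromethylation of an electron-poor quinone C–H with simultaneous tBu loss. Fallback: install the one-carbon handle by radical C–H hydroxymethylation of 6 (glycolic acid, AgNO3/(NH4)2S2O8, Jacobsen–Torssell type), then convert CH2OH to CH2Cl with HCl, which also removes tBu.
3. Step 13: Ni/alkenylalane coupling in the presence of the acidic hydroxyquinone. Fallback: quench the alkenylalane with I2 to isolate the (E)-vinyl iodide, convert it to the alkenylzinc, and couple under Pd or Cu catalysis with the O-acetate of 7; then remove the acetate with K2CO3/MeOH (two extra steps).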